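**Retrosynthetic overview**

1. Last disconnection, C9–C10 (ring B, quaternary C10): a cobalt-hydride hydrogen-atom-transfer radical cycloisomerisation of a ring-A exo-methylene allylic cinnamate onto a tethered (Z)-enedial. This one step sets C10 and C9 and leaves the C7=C8 enal.
2. The (Z)-enedial (C8, C9, C11, C12) is unmasked from a 3-alkylfuran with singlet oxygen, so the cis geometry that leads to the 9β-formyl group comes from the heterocycle.
3. The cinnamate is built on the C1 alcohol from a bromoacetate and benzaldehyde (Wittig). C1 comes from Luche reduction of an exocyclic enone, cis to the side chain.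
4. C5 and the side chain: copper-catalysed enantioselective conjugate addition of a 2-(furan-3-yl)ethylzinc reagent to 4,4-dimethylcyclohex-2-enone, with methylenation of the enolate in the same flask.
5. Ring A is made first (isobutyraldehyde + methyl vinyl ketone annulation); ring B is made last, in the radical step.

Assumption: 3-(2-bromoethyl)furan is commercially available. Drimane numbering (C1–C12) is used for positions in the bicyclic products and their precursors.

**Route**

Step 1
Reactants: 1 isobutyraldehyde (2-methylpropanal); 2 methyl vinyl ketone (but-3-en-2-one)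
Product: 4 4,4-dimethylcyclohex-2-en-1-one, via keto aldehyde 3 (not isolated)
Conditions: cat. H2SO4, toluene, 45 °C, then reflux (Dean–Stark)
Reagents that add atoms: none
Why: Acid-catalysed Michael addition of the enol of 1 to 2 gives 3, which closes by intramolecular aldol condensation (Robinson-type annulation); no stereocentre is formed.

Step 2
Reactants: 4 4,4-dimethylcyclohex-2-en-1-one; 5 3-(2-bromoethyl)furan
Product: 11 (3S)-3-[2-(furan-3-yl)ethyl]-4,4-dimethyl-2-methylidenecyclohexan-1-one, via Grignard reagent 6 (not isolated), via diorganozinc 7 (not isolated), via zinc enolate 8 (not isolated), via Mannich base 9 (not isolated), via ammonium iodide 10 (not isolated)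
Conditions: 5 (2.6 equiv), Mg, THF, 40 °C; ZnCl2 (1.3 equiv), then 1,4-dioxane, filter; Cu(OTf)2 (2 mol%), (S,R,R)-phosphoramidite L1 [O,O'-(S)-1,1'-binaphthyl-2,2'-diyl N,N-bis((R)-1-phenylethyl)phosphoramidite, C36H30NO2P] (4 mol%), 4, toluene, −30 °C; then CH2=NMe2+ I−, THF, −30 to 0 °C; then MeI, 22 °C; then sat. aq NaHCO3, 22 °C
Reagents that add atoms: Eschenmoser's salt (N,N-dimethylmethylideneammonium iodide), C=[N+](C)C.[I-]
Why: Feringa-type copper–phosphoramidite enantioselective conjugate addition of dialkylzinc 7 (this enone is a benchmark substrate; the (S,R,R) ligand gives the 3R enolate 8 and so fixes C5, whose descriptor becomes S in 11 only through a priority change), then regiospecific Mannich trapping of 8 with Eschenmoser's salt and Hofmann-type E1cB elimination of the quaternised amine give the exo-enone, the transient C2 centre of 9 being destroyed.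

Step 3
Reactants: 11 (3S)-3-[2-(furan-3-yl)ethyl]-4,4-dimethyl-2-methylidenecyclohexan-1-one
Product: 12 (1R,3S)-3-[2-(furan-3-yl)ethyl]-4,4-dimethyl-2-methylidenecyclohexan-1-ol
Conditions: NaBH4, CeCl3·7H2O, MeOH, −78 °C
Reagents that add atoms: none
Why: Luche 1,2-reduction in which hydride adds to the carbonyl face opposite the C3 side chain (axial side chain blocks axial attack in one chair, and axial attack in the other chair comes from the same side), so the new C1 carbinol is cis to the side chain.

Step 4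
Reactants: 12 (1R,3S)-3-[2-(furan-3-yl)ethyl]-4,4-dimethyl-2-methylidenecyclohexan-1-ol; 13 benzaldehyde
Product: 17 (1R,3S)-3-[2-(furan-3-yl)ethyl]-4,4-dimethyl-2-methylidenecyclohexyl (2E)-3-phenylprop-2-enoate, via bromoacetate 14 (not isolated), via phosphonium bromide 15 (not isolated), via phosphorus ylide 16 (not isolated)
Conditions: BrCH2COBr, 2,6-lutidine, CH2Cl2, 0 °C; then PPh3, 22 °C; then 13, sat. aq NaHCO3, 22 °C
Reagents that add atoms: bromoacetyl bromide, BrCC(Br)=O
Why: O-acylation followed by a one-pot Wittig olefination, in which PPh3 alkylation and bicarbonate give the ester-stabilised ylide that reacts E-selectively with benzaldehyde; no stereocentre is touched.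

Step 5
Reactants: 17 (1R,3S)-3-[2-(furan-3-yl)ethyl]-4,4-dimethyl-2-methylidenecyclohexyl (2E)-3-phenylprop-2-enoate
Product: 19 (1R,3S)-3-[(3Z)-3-formyl-5-oxopent-3-en-1-yl]-4,4-dimethyl-2-methylidenecyclohexyl (2E)-3-phenylprop-2-enoate, via endoperoxide 18 (not isolated)
Conditions: O2, tetraphenylporphyrin (0.5 mol%), visible light, CH2Cl2, −78 °C; then Me2S, −78 to 0 °C; used crude at once
Reagents that add atoms: dioxygen, O=O
Why: Singlet-oxygen [4+2] cycloaddition to the electron-rich furan (far faster than any reaction at the 1,1-disubstituted alkene or the cinnamate) and reductive cleavage of the endoperoxide by Me2S unmask the 2-substituted (Z)-but-2-enedial, whose cis geometry is inherited from the ring.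

Step 6
Reactants: 19 (1R,3S)-3-[(3Z)-3-formyl-5-oxopent-3-en-1-yl]-4,4-dimethyl-2-methylidenecyclohexyl (2E)-3-phenylprop-2-enoate
Product: 20 (1R,4aS,8R,8aS)-7,8-diformyl-4,4,8a-trimethyl-1,2,3,4,4a,5,8,8a-octahydronaphthalen-1-yl (2E)-3-phenylprop-2-enoate (the target, 1β-(E)-cinnamoyloxypolygodial)
Conditions: Co(salen)Cl [C36H52ClCoN2O2; salen = N,N'-bis(3,5-di-tert-butylsalicylidene)cyclohexane-1,2-diamine dianion] (5 mol%), PhSiH3 (10 mol%), benzene (0.01 M), 22 °C, Ar
Reagents that add atoms: none
Why: Proposed new method: trivalent cobalt hydride (from Co(salen)Cl and PhSiH3) transfers a hydrogen atom to the exocyclic methylene, creating the C10 methyl and a tertiary C10 radical, which closes ring B by 6-endo Giese addition to C9 of the enedial through a chair transition state with the C1 ester and C5 tether equatorial, bonding on the α face away from the axial C4 methyl (trans ring fusion, C10 methyl β) and placing the C9 formyl group, which is trans to the tether on the Z alkene, equatorial (9β), after which the tertiary α-formyl C8 radical returns a C7 hydrogen atom to divalent cobalt (the chain-transfer step known for methacrylate radicals) to leave the C7=C8 enal and regenerate the hydride; the closest known reactions are cobalt–salen hydrogen-atom-transfer cycloisomerisation of dienes and iron-mediated hydrogen-atom-transfer Giese cyclisations onto enals.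

**Compound list**

1 | isobutyraldehyde (2-methylpropanal) | CC(C)C=O | starting material
2 | methyl vinyl ketone (but-3-en-2-one) | CC(=O)C=C | starting material
3 | 2,2-dimethyl-5-oxohexanal | CC(=O)CCC(C)(C)C=O | intermediate
4 | 4,4-dimethylcyclohex-2-en-1-one | CC1(C)CCC(=O)C=C1 | intermediate
5 | 3-(2-bromoethyl)furan | BrCCc1ccoc1 | starting material
6 | [2-(furan-3-yl)ethyl]magnesium bromide | Br[Mg]CCc1ccoc1 | intermediate
7 | bis[2-(furan-3-yl)ethyl]zinc | C(Cc1ccoc1)[Zn]CCc1ccoc1 | intermediate
8 | [(3R)-3-[2-(furan-3-yl)ethyl]-4,4-dimethylcyclohex-1-en-1-olato][2-(furan-3-yl)ethyl]zinc | CC1(C)CCC(O[Zn]CCc2ccoc2)=C[C@H]1CCc1ccoc1 | intermediate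
9 | (2S,3R)-2-[(dimethylamino)methyl]-3-[2-(furan-3-yl)ethyl]-4,4-dimethylcyclohexan-1-one | CC1(C)CCC(=O)[C@H](CN(C)C)[C@H]1CCc1ccoc1 | intermediate
10 | 1-[(1S,2R)-2-[2-(furan-3-yl)ethyl]-3,3-dimethyl-6-oxocyclohexyl]-N,N,N-trimethylmethanaminium iodide | CC1(C)CCC(=O)[C@H](C[N+](C)(C)C)[C@H]1CCc1ccoc1.[I-] | intermediate
11 | (3S)-3-[2-(furan-3-yl)ethyl]-4,4-dimethyl-2-methylidenecyclohexan-1-one | CC1(C)CCC(=O)C(=C)[C@H]1CCc1ccoc1 | intermediate
12 | (1R,3S)-3-[2-(furan-3-yl)ethyl]-4,4-dimethyl-2-methylidenecyclohexan-1-ol | CC1(C)CC[C@@H](O)C(=C)[C@H]1CCc1ccoc1 | intermediate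
13 | benzaldehyde | O=Cc1ccccc1 | starting material
14 | (1R,3S)-3-[2-(furan-3-yl)ethyl]-4,4-dimethyl-2-methylidenecyclohexyl 2-bromoacetate | CC1(C)CC[C@@H](OC(=O)CBr)C(=C)[C@H]1CCc1ccoc1 | intermediate
15 | (2-{[(1R,3S)-3-[2-(furan-3-yl)ethyl]-4,4-dimethyl-2-methylidenecyclohexyl]oxy}-2-oxoethyl)triphenylphosphonium bromide | CC1(C)CC[C@@H](OC(=O)C[P+](c2ccccc2)(c2ccccc2)c2ccccc2)C(=C)[C@H]1CCc1ccoc1.[Br-] | intermediate
16 | (1R,3S)-3-[2-(furan-3-yl)ethyl]-4,4-dimethyl-2-methylidenecyclohexyl 2-(triphenyl-λ5-phosphanylidene)acetate | CC1(C)CC[C@@H](OC(=O)C=P(c2ccccc2)(c2ccccc2)c2ccccc2)C(=C)[C@H]1CCc1ccoc1 | intermediate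
17 | (1R,3S)-3-[2-(furan-3-yl)ethyl]-4,4-dimethyl-2-methylidenecyclohexyl (2E)-3-phenylprop-2-enoate | CC1(C)CC[C@@H](OC(=O)/C=C/c2ccccc2)C(=C)[C@H]1CCc1ccoc1 | intermediate
18 | (1R,3S)-4,4-dimethyl-2-methylidene-3-[2-(2,3,7-trioxabicyclo[2.2.1]hept-5-en-5-yl)ethyl]cyclohexyl (2E)-3-phenylprop-2-enoate (both bridgehead diastereomers) | CC1(C)CC[C@@H](OC(=O)/C=C/c2ccccc2)C(=C)[C@H]1CCC1=CC2OOC1O2 | intermediate
19 | (1R,3S)-3-[(3Z)-3-formyl-5-oxopent-3-en-1-yl]-4,4-dimethyl-2-methylidenecyclohexyl (2E)-3-phenylprop-2-enoate | CC1(C)CC[C@@H](OC(=O)/C=C/c2ccccc2)C(=C)[C@H]1CC/C(C=O)=C/C=O | intermediate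
20 | (1R,4aS,8R,8aS)-7,8-diformyl-4,4,8a-trimethyl-1,2,3,4,4a,5,8,8a-octahydronaphthalen-1-yl (2E)-3-phenylprop-2-enoate | CC1(C)CC[C@@H](OC(=O)/C=C/c2ccccc2)[C@]2(C)[C@@H](C=O)C(C=O)=CC[C@@H]12 | target

**Totals**

Total step count: 6. Longest linear sequence: 6 steps (1 + 2 → 4 → 11 → 12 → 17 → 19 → 20).

**Steps most likely to fail, with fallbacks**

Step 6 (radical cycloisomerisation). Reversible hydrogen-atom transfer could isomerise the (Z)-enedial to E (giving the 9-epimer), isomerise the exo-methylene into the ring, or remove the C9 hydrogen instead of a C7 hydrogen. The fallback sets out from 19 and comes back at 20, and separates C–C bond formation from desaturation. The cyclisation is run reductively with Fe(acac)3 and PhSiH3 in EtOH at 60 °C (hydrogen-atom-transfer Giese cyclisation with radical–polar crossover and protonation of the enolate) to give the saturated dialdehyde F1. Its less hindered C12 aldehyde is converted into the triethylsilyl enol ether F2 (Et3SiOTf, Et3N, CH2Cl2, −78 °C). F2 is then dehydrogenated with Pd(OAc)2 in MeCN (Saegusa–Ito oxidation, β-hydride elimination towards the C7 methylene) to give 20.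

Step 5 (furan to (Z)-enedial). The free cis-enedial may isomerise to E, hydrate, or not survive handling. The fallback sets out from 17 and comes back at 19. Direct anodic methoxylation of the furan (constant current, carbon electrodes, MeOH, Et4NOTs, −20 °C; the furan is oxidised at a much lower potential than the other alkenes) gives the storable 2,5-dimethoxy-2,5-dihydrofuran F3, a masked cis-enedial. F3 is opened with wet Amberlyst-15 in acetone–water at 0 °C immediately before step 6 to give 19.

Step 2 (conjugate addition, Mannich trapping, elimination in one flask). The zinc enolate may react sluggishly with Eschenmoser's salt, or the telescoped elimination may isomerise the exo-enone. The fallback sets out from 4 and comes back at 11. After the same copper-catalysed addition of 7 to 4, enolate 8 is quenched with Me3SiCl and the silyl enol ether F4 is isolated. A regiospecific Mukaiyama aldol reaction with aqueous formaldehyde (Yb(OTf)3, THF–H2O) gives the hydroxymethyl ketone F5. Mesylation (MsCl, Et3N, 0 °C) gives the mesylate F6, and elimination with DBU gives 11.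

**Further compounds**

F1 | step 6 | (1R,4aS,8S,8aS)-7,8-diformyl-4,4,8a-trimethyldecahydronaphthalen-1-yl (2E)-3-phenylprop-2-enoate (C7 epimers) | CC1(C)CC[C@@H](OC(=O)/C=C/c2ccccc2)[C@]2(C)[C@@H](C=O)C(C=O)CC[C@@H]12
F2 | step 6 | (1R,4aS,8S,8aS)-8-formyl-4,4,8a-trimethyl-7-{[(triethylsilyl)oxy]methylidene}decahydronaphthalen-1-yl (2E)-3-phenylprop-2-enoate | CC1(C)CC[C@@H](OC(=O)/C=C/c2ccccc2)[C@]2(C)[C@@H](C=O)C(=CO[Si](CC)(CC)CC)CC[C@@H]12
F3 | step 5 | (1R,3S)-3-[2-(2,5-dimethoxy-2,5-dihydrofuran-3-yl)ethyl]-4,4-dimethyl-2-methylidenecyclohexyl (2E)-3-phenylprop-2-enoate (acetal diastereomers) | CC1(C)CC[C@@H](OC(=O)/C=C/c2ccccc2)C(=C)[C@H]1CCC1=CC(OC)OC1OC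
F4 | step 2 | {[(3R)-3-[2-(furan-3-yl)ethyl]-4,4-dimethylcyclohex-1-en-1-yl]oxy}trimethylsilane | CC1(C)CCC(O[Si](C)(C)C)=C[C@H]1CCc1ccoc1
F5 | step 2 | (2S,3R)-3-[2-(furan-3-yl)ethyl]-2-(hydroxymethyl)-4,4-dimethylcyclohexan-1-one | CC1(C)CCC(=O)[C@H](CO)[C@H]1CCc1ccoc1
F6 | step 2 | [(1S,2R)-2-[2-(furan-3-yl)ethyl]-3,3-dimethyl-6-oxocyclohexyl]methyl methanesulfonate | CC1(C)CCC(=O)[C@H](COS(C)(=O)=O)[C@H]1CCc1ccoc1
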